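The plan rests on forming the C2–C3 bond of ring C last. In the target, C2 is a methine bound to O1 and ring B, and a single methylene (C3) separates it from the C4 ketone, so a ketone-stabilised carbene placed on C3 can be inserted into one C–H bond of an O1-bound benzylic CH2. One rhodium-catalysed operation should close ring C and create the only stereocentre under catalyst control. The substrate is an achiral diazomethyl ketone on a fully substituted ring A (three methoxy groups, C8 prenyl) whose ortho oxygen carries the 4-benzyloxybenzyl group that becomes C2 and ring B. A final BCl3 step frees the 5- and 4'-hydroxyls.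

Key step: step 7

Assumption: the sense of asymmetric induction of Rh2(PTTL)4 with this substrate cannot be predicted with confidence. The configuration of 14 is to be assigned on the first run, and whichever catalyst enantiomer delivers the 2S isomer is used.

Design of the key-step substrate:
- O5 stays a methyl ether. It flanks the carbene, so it must offer neither an activated C–H bond nor a migrating group. A benzyl, allyl or MOM group there would open a second insertion or rearrangement channel, and a free OH would undergo O–H insertion.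
- Ring B carries a benzyl ether. A para alkoxy donor raises the hydride-donor ability of the C2–H bonds, and BCl3 removes it in the same flask as the chelated 5-methyl group. Hydrogenolysis is excluded by the prenyl alkene.
- The C3–C4 unit enters as an acetyl group and becomes the diazoketone by base-mediated diazo transfer. This avoids a hindered 2,6-disubstituted benzoic acid and an acid chloride next to an acid-labile 4-alkoxybenzyl ether.

Step 1
Reactants: 1 3,4,5-trimethoxyphenol
Product: 2 1,2,3-trimethoxy-5-(methoxymethoxy)benzene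
Conditions: MOMCl (1.3 equiv), i-Pr2NEt (1.5 equiv), CH2Cl2, 0 °C → rt
Reagents that add atoms: chloromethyl methyl ether, COCCl
Why: Williamson-type O-alkylation of the phenol by an alpha-chloro ether gives the MOM acetal, which serves as the directing group for both metalations that follow.

Step 2
Reactants: 2 1,2,3-trimethoxy-5-(methoxymethoxy)benzene; 3 prenyl bromide
Product: 5 1,2,3-trimethoxy-5-(methoxymethoxy)-4-(3-methylbut-2-en-1-yl)benzene, via aryllithium 4 (not isolated)
Conditions: n-BuLi (1.1 equiv), THF, 0 °C, 1 h; CuI (10 mol %), then 3 (1.3 equiv), −78 °C → rt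
Reagents that add atoms: prenyl bromide 3, CC(C)=CCBr
Why: Directed ortho-metalation removes a ring hydrogen flanked by OMOM and OMe (the two such sites are equivalent by symmetry), and copper-catalysed allylic substitution of the aryllithium on prenyl bromide should take place at the unhindered primary carbon to give the linear prenyl arene.

Step 3
Reactants: 5 1,2,3-trimethoxy-5-(methoxymethoxy)-4-(3-methylbut-2-en-1-yl)benzene; 6 N-methoxy-N-methylacetamide
Product: 8 1-[2-(methoxymethoxy)-4,5,6-trimethoxy-3-(3-methylbut-2-en-1-yl)phenyl]ethanone, via aryllithium 7 (not isolated)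
Conditions: n-BuLi (1.2 equiv), TMEDA (1.2 equiv), THF, −20 °C → 0 °C, 1 h; then 6 (1.5 equiv), −78 °C → 0 °C; aq. NH4Cl
Reagents that add atoms: N-methoxy-N-methylacetamide 6, CC(=O)N(C)OC
Why: A second directed ortho-metalation should take the one remaining ring hydrogen, again between OMOM and OMe, faster than the prenyl CH2 (whose anion would be twisted out of conjugation by two ortho groups and destabilised by the dialkylated allyl terminus), and Weinreb ketone synthesis then acylates the aryllithium once through the chelated tetrahedral adduct.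

Step 4
Reactants: 8 1-[2-(methoxymethoxy)-4,5,6-trimethoxy-3-(3-methylbut-2-en-1-yl)phenyl]ethanone
Product: 9 1-[2-hydroxy-4,5,6-trimethoxy-3-(3-methylbut-2-en-1-yl)phenyl]ethanone
Conditions: aq. HCl (3 M, 2 equiv), MeOH, rt
Reagents that add atoms: none
Why: Acid-catalysed acetal exchange with methanol removes the MOM group, which is made unusually labile by the neighbouring ketone, under conditions mild enough that the prenyl alkene should neither hydrate nor cyclise onto the freed phenol.

Step 5
Reactants: 9 1-[2-hydroxy-4,5,6-trimethoxy-3-(3-methylbut-2-en-1-yl)phenyl]ethanone; 10 4-(benzyloxy)benzyl chloride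
Product: 11 1-[2-{[4-(benzyloxy)phenyl]methoxy}-4,5,6-trimethoxy-3-(3-methylbut-2-en-1-yl)phenyl]ethanone
Conditions: 10 (1.2 equiv), K2CO3 (2 equiv), n-Bu4NI (10 mol %), DMF, 60 °C
Reagents that add atoms: 4-(benzyloxy)benzyl chloride 10, ClCc1ccc(OCc2ccccc2)cc1
Why: Williamson ether synthesis in which the chelated phenoxide is alkylated on oxygen by a reactive benzylic halide under iodide catalysis, C-alkylation being excluded because both ortho positions and the para position are substituted.

Step 6
Reactants: 11 1-[2-{[4-(benzyloxy)phenyl]methoxy}-4,5,6-trimethoxy-3-(3-methylbut-2-en-1-yl)phenyl]ethanone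
Product: 13 2-diazo-1-[2-{[4-(benzyloxy)phenyl]methoxy}-4,5,6-trimethoxy-3-(3-methylbut-2-en-1-yl)phenyl]ethanone, via trifluoromethyl 1,3-diketone 12 (not isolated)
Conditions: LiN(SiMe3)2 (1.1 equiv), THF, −78 °C; CF3CO2CH2CF3 (1.2 equiv), −78 °C; aq. HCl work-up; then MsN3 (1.5 equiv), Et3N (1.5 equiv), H2O (1 equiv), MeCN, rt
Reagents that add atoms: methanesulfonyl azide, CS(=O)(=O)N=[N+]=[N-]; 2,2,2-trifluoroethyl trifluoroacetate, O=C(OCC(F)(F)F)C(F)(F)F (its CF3CO group is carried only by 12)
Why: Detrifluoroacetylative diazo transfer, that is a Claisen condensation of the methyl ketone enolate with the trifluoroacetate followed by Regitz diazo transfer to the activated 1,3-dicarbonyl and loss of the trifluoroacetyl group on the sulfonamide, is a base-only sequence that should spare the acid-labile 4-alkoxybenzyl ether and the alkene.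

Step 7
Reactants: 13 2-diazo-1-[2-{[4-(benzyloxy)phenyl]methoxy}-4,5,6-trimethoxy-3-(3-methylbut-2-en-1-yl)phenyl]ethanone
Product: 14 (2S)-2-[4-(benzyloxy)phenyl]-5,6,7-trimethoxy-8-(3-methylbut-2-en-1-yl)-2,3-dihydro-4H-chromen-4-one
Conditions: Rh2(PTTL)4 (dirhodium tetrakis[N-phthaloyl-tert-leucinate], 2 mol %, enantiomer selected for the 2S product), CH2Cl2, 4 Å MS, 0 °C, 13 added over 2 h (final 0.01 M)
Reagents that add atoms: none
Why: The catalyst expels N2 from 13 to give an electrophilic rhodium carbene at C3; the acyl group, flanked by two ortho oxygens, is twisted out of the ring plane and holds the carbene beside the O1–CH2 group, where a concerted, asynchronous three-centre transition state (hydride-like shift from the benzylic carbon together with C2–C3 bond formation) should deliver the chromanone and release the catalyst. The closest known reaction type is the chiral dirhodium tetracarboxylate-catalysed intramolecular C–H insertion of 2-alkoxyaryl diazoketones to chroman-4-ones and of aryl benzyl ethers to 2-aryl-2,3-dihydrobenzofurans. Ring C closes by C–C bond formation in a 1,6-insertion (ring atoms C3, C4, C4a, C8a, O1, C2), the reacting C–H bond lying alpha to O1. The C2 stereocentre is set by the catalyst alone, whose phthalimido and tert-butyl groups should let only one of the two enantiotopic benzylic hydrogens reach the carbene, the sense of induction being secured as stated in the assumption. The step needs insertion at O1–CH2 to win over ylide formation at O1 followed by a 1,2-benzyl (Stevens) shift, over insertion into the C5 methoxy group and over attack on the prenyl alkene: the benzylic C–H bonds are activated by both O1 and the 4-benzyloxyphenyl ring whereas OCH3 offers only primary C–H bonds, O1 is a weakly basic aryl ether oxygen crowded by the C8 prenyl group and the bulky carboxylate ligands, and the alkene cannot reach C3 within the same molecule and is kept from a second molecule by slow addition at high dilution in a non-coordinating solvent.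

Step 8
Reactants: 14 (2S)-2-[4-(benzyloxy)phenyl]-5,6,7-trimethoxy-8-(3-methylbut-2-en-1-yl)-2,3-dihydro-4H-chromen-4-one
Product: 15 (2S)-5-hydroxy-2-(4-hydroxyphenyl)-6,7-dimethoxy-8-(3-methylbut-2-en-1-yl)-2,3-dihydro-4H-chromen-4-one (CNP0104932.1)
Conditions: BCl3 (1 M in CH2Cl2, 4 equiv), C6HMe5 (3 equiv), CH2Cl2, −78 °C → 0 °C, quenched as soon as the 5-methyl ether is consumed; MeOH then aq. NaHCO3 at −78 °C
Reagents that add atoms: none
Why: Lewis acid ether cleavage in which boron chelated between the C4 carbonyl and O5 should remove only the 5-methyl group while the same reagent cleaves the aryl benzyl ether at low temperature, pentamethylbenzene capturing the benzyl cation by Friedel–Crafts alkylation so that neither the prenyl alkene nor ring B is benzylated and C2 is left untouched.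

Compound list
1 | 3,4,5-trimethoxyphenol | COc1cc(O)cc(OC)c1OC | starting material
2 | 1,2,3-trimethoxy-5-(methoxymethoxy)benzene | COCOc1cc(OC)c(OC)c(OC)c1 | intermediate
3 | prenyl bromide (1-bromo-3-methylbut-2-ene) | CC(C)=CCBr | starting material
4 | [2-(methoxymethoxy)-4,5,6-trimethoxyphenyl]lithium | [Li]c1c(OCOC)cc(OC)c(OC)c1OC | intermediate (not isolated)
5 | 1,2,3-trimethoxy-5-(methoxymethoxy)-4-(3-methylbut-2-en-1-yl)benzene | COCOc1cc(OC)c(OC)c(OC)c1CC=C(C)C | intermediate
6 | N-methoxy-N-methylacetamide | CC(=O)N(C)OC | starting material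
7 | [2-(methoxymethoxy)-4,5,6-trimethoxy-3-(3-methylbut-2-en-1-yl)phenyl]lithium | [Li]c1c(OC)c(OC)c(OC)c(CC=C(C)C)c1OCOC | intermediate (not isolated)
8 | 1-[2-(methoxymethoxy)-4,5,6-trimethoxy-3-(3-methylbut-2-en-1-yl)phenyl]ethanone | CC(=O)c1c(OC)c(OC)c(OC)c(CC=C(C)C)c1OCOC | intermediate
9 | 1-[2-hydroxy-4,5,6-trimethoxy-3-(3-methylbut-2-en-1-yl)phenyl]ethanone | CC(=O)c1c(OC)c(OC)c(OC)c(CC=C(C)C)c1O | intermediate
10 | 4-(benzyloxy)benzyl chloride | ClCc1ccc(OCc2ccccc2)cc1 | starting material
11 | 1-[2-{[4-(benzyloxy)phenyl]methoxy}-4,5,6-trimethoxy-3-(3-methylbut-2-en-1-yl)phenyl]ethanone | CC(=O)c1c(OC)c(OC)c(OC)c(CC=C(C)C)c1OCc1ccc(OCc2ccccc2)cc1 | intermediate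
12 | 1-[2-{[4-(benzyloxy)phenyl]methoxy}-4,5,6-trimethoxy-3-(3-methylbut-2-en-1-yl)phenyl]-4,4,4-trifluorobutane-1,3-dione | O=C(CC(=O)C(F)(F)F)c1c(OC)c(OC)c(OC)c(CC=C(C)C)c1OCc1ccc(OCc2ccccc2)cc1 | intermediate (not isolated)
13 | 2-diazo-1-[2-{[4-(benzyloxy)phenyl]methoxy}-4,5,6-trimethoxy-3-(3-methylbut-2-en-1-yl)phenyl]ethanone | [N-]=[N+]=CC(=O)c1c(OC)c(OC)c(OC)c(CC=C(C)C)c1OCc1ccc(OCc2ccccc2)cc1 | intermediate
14 | (2S)-2-[4-(benzyloxy)phenyl]-5,6,7-trimethoxy-8-(3-methylbut-2-en-1-yl)-2,3-dihydro-4H-chromen-4-one | COc1c(OC)c2c(c(CC=C(C)C)c1OC)O[C@H](c1ccc(OCc3ccccc3)cc1)CC2=O | intermediate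
15 | (2S)-5-hydroxy-2-(4-hydroxyphenyl)-6,7-dimethoxy-8-(3-methylbut-2-en-1-yl)-2,3-dihydro-4H-chromen-4-one | COc1c(O)c2c(c(CC=C(C)C)c1OC)O[C@H](c1ccc(O)cc1)CC2=O | target

Total step count: 8.
Longest linear sequence: 8 steps (1 → 15).

Steps most likely to fail

Step 7. The carbene may be captured by the O1 lone pair and rearrange by a 1,2-benzyl shift instead of inserting, or the two enantiotopic benzylic hydrogens may be poorly distinguished, so that the ring closes with low enantiomeric purity. Fallback, setting out from 9 and returning at 14: condensation of 9 with N,N-dimethylformamide dimethyl acetal (toluene, 90 °C) should give the enaminone (E)-3-(dimethylamino)-1-[2-hydroxy-4,5,6-trimethoxy-3-(3-methylbut-2-en-1-yl)phenyl]prop-2-en-1-one F1. F1 closes under mild acid (AcOH, 50 °C) with loss of dimethylamine to 5,6,7-trimethoxy-8-(3-methylbut-2-en-1-yl)-4H-chromen-4-one F2. Rhodium-catalysed asymmetric 1,4-addition (Hayashi–Miyaura reaction) of 4-(benzyloxy)phenylboronic acid to F2 ([Rh(OH)(cod)]2 with an electron-poor atropisomeric bisphosphine, toluene/H2O, rt) then forms the C2–aryl bond and gives 14. The ligand enantiomer is chosen for the 2S product.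

Step 8. The prenyl alkene may add HCl or be alkylated while the ethers are cleaved, demethylation may run on to the 6-methoxy group, and Lewis-acid-promoted opening of ring C at the C2–O1 bond with reclosure would erode the configuration at C2. Fallback, setting out from 14 and returning at 15: MgI2·OEt2 (THF, 60 °C), in which a magnesium chelate between the C4 carbonyl and O5 directs iodide to the 5-methyl group only, should give (2S)-2-[4-(benzyloxy)phenyl]-5-hydroxy-6,7-dimethoxy-8-(3-methylbut-2-en-1-yl)-2,3-dihydro-4H-chromen-4-one F3. The benzyl ether is then cleaved reductively without any Lewis acid by Pd(OAc)2 (5 mol %), Et3SiH and Et3N in CH2Cl2 at rt, conditions that leave trisubstituted alkenes alone. This should give the 4'-O-triethylsilyl ether (2S)-5-hydroxy-6,7-dimethoxy-8-(3-methylbut-2-en-1-yl)-2-{4-[(triethylsilyl)oxy]phenyl}-2,3-dihydro-4H-chromen-4-one F4, which is hydrolysed during a dilute citric acid/MeOH work-up to 15.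

Step 3. Deprotonation may take place at the doubly activated prenyl CH2 instead of on the ring, or the hindered aryllithium may enolise the amide instead of adding to it. Fallback, setting out from 1 and returning at 9 (it replaces steps 1–4 and generates no organolithium in the presence of the prenyl group): Friedel–Crafts acetylation of 1 (AcOH, BF3·OEt2, 80 °C) gives 1-(2-hydroxy-4,5,6-trimethoxyphenyl)ethanone F5. Copper-catalysed O-alkylation with 3-chloro-3-methylbut-1-yne (CuCl2·2H2O cat., DBU, MeCN, 0 °C) gives 1-[4,5,6-trimethoxy-2-(2-methylbut-3-yn-2-yloxy)phenyl]ethanone F6. Semi-hydrogenation (H2, Pd on CaCO3 poisoned with Pb(OAc)2, quinoline, EtOAc) gives 1-[4,5,6-trimethoxy-2-(2-methylbut-3-en-2-yloxy)phenyl]ethanone F7. Aromatic Claisen rearrangement of F7 (N,N-diethylaniline, 130 °C) to the only free ortho position delivers the linear prenyl group and gives 9.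

Further compounds
F1 | step 7 | (E)-3-(dimethylamino)-1-[2-hydroxy-4,5,6-trimethoxy-3-(3-methylbut-2-en-1-yl)phenyl]prop-2-en-1-one | CN(C)/C=C/C(=O)c1c(OC)c(OC)c(OC)c(CC=C(C)C)c1O
F2 | step 7 | 5,6,7-trimethoxy-8-(3-methylbut-2-en-1-yl)-4H-chromen-4-one | O=c1ccoc2c(CC=C(C)C)c(OC)c(OC)c(OC)c12
F3 | step 8 | (2S)-2-[4-(benzyloxy)phenyl]-5-hydroxy-6,7-dimethoxy-8-(3-methylbut-2-en-1-yl)-2,3-dihydro-4H-chromen-4-one | COc1c(O)c2c(c(CC=C(C)C)c1OC)O[C@H](c1ccc(OCc3ccccc3)cc1)CC2=O
F4 | step 8 | (2S)-5-hydroxy-6,7-dimethoxy-8-(3-methylbut-2-en-1-yl)-2-{4-[(triethylsilyl)oxy]phenyl}-2,3-dihydro-4H-chromen-4-one | COc1c(O)c2c(c(CC=C(C)C)c1OC)O[C@H](c1ccc(O[Si](CC)(CC)CC)cc1)CC2=O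
F5 | step 3 | 1-(2-hydroxy-4,5,6-trimethoxyphenyl)ethanone | CC(=O)c1c(O)cc(OC)c(OC)c1OC
F6 | step 3 | 1-[4,5,6-trimethoxy-2-(2-methylbut-3-yn-2-yloxy)phenyl]ethanone | CC(=O)c1c(OC(C)(C)C#C)cc(OC)c(OC)c1OC
F7 | step 3 | 1-[4,5,6-trimethoxy-2-(2-methylbut-3-en-2-yloxy)phenyl]ethanone | CC(=O)c1c(OC(C)(C)C=C)cc(OC)c(OC)c1OC
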